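**Retrosynthetic overview**

1. Target 15 ← chloroacetate 11 + 3,4-dihydroxybenzaldehyde 12 by a one-pot Wittig reaction; the ester oxygen is carried from the first C–C coupling and no protecting groups are used.
2. 11 ← acyclic-tethered allylic bromide 7 by one cationic cascade that follows the late biosynthesis (FPP → bisabolyl → cuprenyl → chamigrenyl cation → bridged myltaylyl cation → loss of H+): spiro C7 cation, then bridged cation, then exocyclic olefin. Bonds made: C1–C6, then C2–C7.
3. 7 ← Z-ene-diol 5 ← Z-iodoalkene 3 (from propargyl alcohol 1) + β-homocyclocitral 4; the asymmetric coupling sets C4, which relays C6, C7 and C2.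
4. Ring order: ring B (gem-dimethylcyclohexane) is bought in 4; ring A and the one-carbon bridge of the norbornane are closed together in step 5.
5. Labels: C4 = ester carbon, C6 = quaternary bridgehead, C7 = methyl-bearing bridge carbon, C2 = CH bridgehead, C3 = methylidene-bearing carbon, C1/C5 = CH2 groups on C6, C15 = methylidene carbon.

Assumption: the target is taken exactly as the SMILES defines it, the (1R,6S,7R,8R) ester; the ligand enantiomer in step 2 is the one that delivers the 4R carbinol (checked by Mosher ester analysis, mirror-image ligand otherwise).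

**Route**

Step 1
Reactants: 1 prop-2-yn-1-ol
Product: 3 (Z)-3-iodo-2-methylprop-2-en-1-ol, via alkenylmagnesium alkoxide 2 (not isolated)
Conditions: MeMgBr (3 equiv), CuI (10 mol %), Et2O/THF, −10 °C to rt; then I2, −30 °C to rt; aq. work-up
Reagents that add atoms: methylmagnesium bromide, C[Mg]Br; iodine, II
Why: Copper-catalysed anti-carbomagnesiation of the propargylic alkoxide (Duboudin reaction) puts methyl on the internal carbon and magnesium cis to the chelating oxygen, and iodinolysis with retention fixes the Z trisubstituted olefin that later becomes C1–C3=C2.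

Step 2
Reactants: 3 (Z)-3-iodo-2-methylprop-2-en-1-ol; 4 2-(2,6,6-trimethylcyclohex-1-en-1-yl)acetaldehyde (β-homocyclocitral)
Product: 5 (2Z,4R)-2-methyl-5-(2,6,6-trimethylcyclohex-1-en-1-yl)pent-2-ene-1,4-diol
Conditions: CrCl2 (10 mol %), (S)-N-[2-(4-isopropyl-4,5-dihydro-1,3-oxazol-2-yl)-6-methylphenyl]methanesulfonamide (11 mol %), 1,8-bis(dimethylamino)naphthalene (11 mol %), NiCl2·(2,9-dimethyl-1,10-phenanthroline) (2 mol %), Mn powder, (C5H5)2ZrCl2, LiCl, MeCN, rt; aq. work-up
Reagents that add atoms: none
Why: Catalytic asymmetric Nozaki–Hiyama–Kishi coupling; the alkenylchromium keeps the Z geometry, the neutral conditions do not enolise or conjugate the β,γ-unsaturated aldehyde, free hydroxyl groups are tolerated, and the chiral sulfonamide–oxazoline ligand sets the C4 carbinol as R.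

Step 3
Reactants: 5 (2Z,4R)-2-methyl-5-(2,6,6-trimethylcyclohex-1-en-1-yl)pent-2-ene-1,4-diol
Product: 6 (2R,3Z)-5-bromo-4-methyl-1-(2,6,6-trimethylcyclohex-1-en-1-yl)pent-3-en-2-ol
Conditions: CBr4 (1.05 equiv), PPh3 (1.1 equiv), CH2Cl2, −40 °C; used crude at once
Reagents that add atoms: carbon tetrabromide, BrC(Br)(Br)Br
Why: Appel bromination; the unhindered primary allylic hydroxyl reacts much faster than the secondary one flanked by the cyclogeranyl group, the low temperature holds back cyclisation to the 2,5-dihydrofuran, and no stereocentre is touched.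

Step 4
Reactants: 6 (2R,3Z)-5-bromo-4-methyl-1-(2,6,6-trimethylcyclohex-1-en-1-yl)pent-3-en-2-ol
Product: 7 (2R,3Z)-5-bromo-4-methyl-1-(2,6,6-trimethylcyclohex-1-en-1-yl)pent-3-en-2-yl chloroacetate
Conditions: (ClCH2CO)2O, 2,6-lutidine, CH2Cl2, −20 to 0 °C
Reagents that add atoms: chloroacetic anhydride, ClCC(=O)OC(=O)CCl
Why: Simple acylation; 2,6-lutidine is too hindered to quaternise the allylic bromide, and the chloroacetate is chosen because its ether oxygen cannot attack cations, it does not ionise under halide abstraction, and it is the handle for the final Wittig step.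

Step 5
Reactants: 7 (2R,3Z)-5-bromo-4-methyl-1-(2,6,6-trimethylcyclohex-1-en-1-yl)pent-3-en-2-yl chloroacetate
Product: 11 (1R,6S,7R,8R)-2,2,6-trimethyl-11-methylidenetricyclo[5.2.2.0(1,6)]undecan-8-yl chloroacetate, via allyl cation 8 (not isolated), via spiro cation 9 (not isolated), via myltaylyl cation 10 (not isolated)
Conditions: AgSbF6 (1.2 equiv), 2,6-di-tert-butyl-4-methylpyridine (1.5 equiv), CH2Cl2 (0.005 M), −78 to −30 °C; chromatography to remove the endo-ester diastereomer
Reagents that add atoms: none
Why: Proposed new method: silver-assisted ionisation of the primary allylic bromide gives allyl cation 8, whose CH2 terminus alkylates the tetrasubstituted ring B olefin at C6 through a six-membered chair-like transition state to give the tertiary spiro cation 9 (the chamigrenyl-type ion of the biosynthesis, but with the ring A olefin placed so that the next closure is Markovnikov and the two biosynthetic Wagner–Meerwein shifts are not needed), C7+ then adds to C2 across the boat of ring A to give the tertiary 2-methyl-2-norbornyl-type cation 10, and the hindered pyridine removes a C15 proton to leave the exocyclic olefin; this is a stepwise intramolecular (3+2) allyl cation–olefin annulation whose closest known relatives are allyl-cation-initiated polyene cyclisations, the acid cyclisation of monocyclofarnesyl derivatives to chamigrenes and the closure of a terpinyl-type cation onto an enol acetate to give camphor; C6, C7 and C2 are set together because both new bonds go to the same face of the ring B olefin from a tether already fixed at C6 (which puts the C7 methyl over the ester-bearing bridge), and the face is chosen by the 4R ester, which prefers to lie trans to the forming C2–C3 bridge on the new five-membered ring (exo), this preference being an expectation and not established; the endo-ester diastereomer has the mirror-image skeleton with the same C4 and is separable.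

Step 6
Reactants: 11 (1R,6S,7R,8R)-2,2,6-trimethyl-11-methylidenetricyclo[5.2.2.0(1,6)]undecan-8-yl chloroacetate; 12 3,4-dihydroxybenzaldehyde
Product: 15 (1R,6S,7R,8R)-2,2,6-trimethyl-11-methylidenetricyclo[5.2.2.0(1,6)]undecan-8-yl (2E)-3-(3,4-dihydroxyphenyl)prop-2-enoate, via phosphonium chloride 13 (not isolated), via phosphorus ylide 14 (not isolated)
Conditions: PPh3, NaI (10 mol %), MeCN, 60 °C; K2CO3, H2O/CH2Cl2, 0 °C; then 12 (3 equiv), THF, 60 °C
Reagents that add atoms: none
Why: One-pot Wittig olefination; the ester-stabilised ylide gives the E cinnamate, reacts with the aldehyde in the presence of the free catechol, and leaves the hindered secondary ester, the exocyclic olefin and all four stereocentres untouched.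

**Compound list**

1 | prop-2-yn-1-ol (propargyl alcohol) | C#CCO | starting material
2 | (Z)-[3-(bromomagnesiooxy)-2-methylprop-1-en-1-yl]magnesium bromide | Br[Mg]/C=C(/C)CO[Mg]Br | intermediate
3 | (Z)-3-iodo-2-methylprop-2-en-1-ol | OC/C(C)=C\I | intermediate
4 | 2-(2,6,6-trimethylcyclohex-1-en-1-yl)acetaldehyde (β-homocyclocitral) | CC1=C(CC=O)C(C)(C)CCC1 | starting material
5 | (2Z,4R)-2-methyl-5-(2,6,6-trimethylcyclohex-1-en-1-yl)pent-2-ene-1,4-diol | CC1=C(C[C@@H](O)/C=C(/C)CO)C(C)(C)CCC1 | intermediate
6 | (2R,3Z)-5-bromo-4-methyl-1-(2,6,6-trimethylcyclohex-1-en-1-yl)pent-3-en-2-ol | CC1=C(C[C@@H](O)/C=C(/C)CBr)C(C)(C)CCC1 | intermediate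
7 | (2R,3Z)-5-bromo-4-methyl-1-(2,6,6-trimethylcyclohex-1-en-1-yl)pent-3-en-2-yl chloroacetate | CC1=C(C[C@@H](OC(=O)CCl)/C=C(/C)CBr)C(C)(C)CCC1 | intermediate
8 | allyl cation from 7 (one resonance form drawn) | CC1=C(C[C@@H](OC(=O)CCl)/C=C(/C)[CH2+])C(C)(C)CCC1 | intermediate
9 | spiro[5.5]undec-3-enyl tertiary cation, 2R ester cis to the cationic carbon | C[C+]1CCCC(C)(C)[C@]12CC(C)=C[C@H](OC(=O)CCl)C2 | intermediate
10 | tertiary myltaylyl (2-methyl-2-norbornyl-type) cation | C[C+]1C[C@]23C[C@@H](OC(=O)CCl)[C@H]1[C@]2(C)CCCC3(C)C | intermediate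
11 | (1R,6S,7R,8R)-2,2,6-trimethyl-11-methylidenetricyclo[5.2.2.0(1,6)]undecan-8-yl chloroacetate | C=C1C[C@]23C[C@@H](OC(=O)CCl)[C@H]1[C@]2(C)CCCC3(C)C | intermediate
12 | 3,4-dihydroxybenzaldehyde | O=Cc1ccc(O)c(O)c1 | starting material
13 | phosphonium chloride of 11 | C=C1C[C@]23C[C@@H](OC(=O)C[P+](c4ccccc4)(c4ccccc4)c4ccccc4)[C@H]1[C@]2(C)CCCC3(C)C.[Cl-] | intermediate
14 | (triphenylphosphoranylidene)acetate of the tricyclic alcohol | C=C1C[C@]23C[C@@H](OC(=O)C=P(c4ccccc4)(c4ccccc4)c4ccccc4)[C@H]1[C@]2(C)CCCC3(C)C | intermediate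
15 | (1R,6S,7R,8R)-2,2,6-trimethyl-11-methylidenetricyclo[5.2.2.0(1,6)]undecan-8-yl (2E)-3-(3,4-dihydroxyphenyl)prop-2-enoate | C=C1C[C@]23C[C@@H](OC(=O)/C=C/c4ccc(O)c(O)c4)[C@H]1[C@]2(C)CCCC3(C)C | target

**Step count and risks**

Total step count: 6. Longest linear sequence: 6 steps (1 → 15); 4 and 12 enter convergently.

The three steps most likely to fail:

Step 5 (the cascade) is the largest risk. Possible leaks are:
- seven-membered closure at C7 instead of spiro closure at C6;
- proton loss from 8 or 9 to trienes or spiro dienes;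
- attack on the wrong face relative to C4, giving the endo ester;
- closure of 9 after a flip of ring B, giving the C7 epimer;
- trapping by the ester carbonyl.

The fallback sets out from 7 and comes back at 11, and splits the cascade into two separately controlled cyclisations. Ionise 7 with AgOTf and excess 2,6-lutidine at −78 °C so that the spiro cation is deprotonated, which gives the spiro diene (2R,6R)-4,7,7-trimethyl-11-methylidenespiro[5.5]undec-3-en-2-yl chloroacetate F1. The cis and trans spiro isomers are separated at this stage. Then close the bridge by protonating the exocyclic olefin of F1 with catalytic TfOH in hexafluoroisopropanol/CH2Cl2 at −40 °C; this regenerates cation 9 and leads through 10 to 11.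

Step 3 (selective bromination) can fail through bromination of the secondary alcohol or cyclisation of the Z bromo alcohol to the 2,5-dihydrofuran. The fallback sets out from 5 and comes back at 7 without ever forming a free bromo alcohol. Silylate the primary hydroxyl selectively (TBSCl, imidazole, −20 °C) to (2R,3Z)-5-(tert-butyldimethylsilyloxy)-4-methyl-1-(2,6,6-trimethylcyclohex-1-en-1-yl)pent-3-en-2-ol F2. Acylate with chloroacetic anhydride to (2R,3Z)-5-(tert-butyldimethylsilyloxy)-4-methyl-1-(2,6,6-trimethylcyclohex-1-en-1-yl)pent-3-en-2-yl chloroacetate F3. Exchange the silyl ether directly for bromide with Ph3PBr2 (CH2Cl2, 0 °C) to give 7.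

Step 2 (asymmetric Ni/Cr coupling) may give low ee or low turnover with the free hydroxyl; the final ee equals the ee set here. The fallback sets out from 3 and 4 and comes back at 5, replacing asymmetric C–C bond formation by asymmetric reduction:
- pivaloylate 3 to (Z)-3-iodo-2-methylprop-2-en-1-yl pivalate F4;
- couple it with 4 under ligand-free conditions (CrCl2, NiCl2 cat., DMF) to racemic (2Z)-4-hydroxy-2-methyl-5-(2,6,6-trimethylcyclohex-1-en-1-yl)pent-2-en-1-yl pivalate F5;
- oxidise with Dess–Martin periodinane to (2Z)-2-methyl-4-oxo-5-(2,6,6-trimethylcyclohex-1-en-1-yl)pent-2-en-1-yl pivalate F6;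
- reduce with (S)-2-methyl-CBS-oxazaborolidine and catecholborane at −78 °C (alkenyl as the large group gives 4R) to (2Z,4R)-4-hydroxy-2-methyl-5-(2,6,6-trimethylcyclohex-1-en-1-yl)pent-2-en-1-yl pivalate F7;
- cleave the pivalate with DIBAL-H to 5.

**Further compounds**

F1 | step 5 | (2R,6R)-4,7,7-trimethyl-11-methylidenespiro[5.5]undec-3-en-2-yl chloroacetate | C=C1CCCC(C)(C)[C@]12CC(C)=C[C@H](OC(=O)CCl)C2
F2 | step 3 | (2R,3Z)-5-(tert-butyldimethylsilyloxy)-4-methyl-1-(2,6,6-trimethylcyclohex-1-en-1-yl)pent-3-en-2-ol | CC1=C(C[C@@H](O)/C=C(/C)CO[Si](C)(C)C(C)(C)C)C(C)(C)CCC1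
F3 | step 3 | (2R,3Z)-5-(tert-butyldimethylsilyloxy)-4-methyl-1-(2,6,6-trimethylcyclohex-1-en-1-yl)pent-3-en-2-yl chloroacetate | CC1=C(C[C@@H](OC(=O)CCl)/C=C(/C)CO[Si](C)(C)C(C)(C)C)C(C)(C)CCC1
F4 | step 2 | (Z)-3-iodo-2-methylprop-2-en-1-yl pivalate | I/C=C(/C)COC(=O)C(C)(C)C
F5 | step 2 | racemic (2Z)-4-hydroxy-2-methyl-5-(2,6,6-trimethylcyclohex-1-en-1-yl)pent-2-en-1-yl pivalate | CC1=C(CC(O)/C=C(/C)COC(=O)C(C)(C)C)C(C)(C)CCC1
F6 | step 2 | (2Z)-2-methyl-4-oxo-5-(2,6,6-trimethylcyclohex-1-en-1-yl)pent-2-en-1-yl pivalate | CC1=C(CC(=O)/C=C(/C)COC(=O)C(C)(C)C)C(C)(C)CCC1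
F7 | step 2 | (2Z,4R)-4-hydroxy-2-methyl-5-(2,6,6-trimethylcyclohex-1-en-1-yl)pent-2-en-1-yl pivalate | CC1=C(C[C@@H](O)/C=C(/C)COC(=O)C(C)(C)C)C(C)(C)CCC1
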